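**Retrosynthetic overview**
1. The C8–O ester is made last: the nine-membered lactone alcohol is acylated with (2Z,4R)-4-(triethylsilyloxy)dec-2-enoic acid, obtained from (R)-γ-decalactone through its butenolide (the ring fixes the Z alkene); one acidic step then frees the C5, C6 and side-chain hydroxyls.
2. The lactone C2(=O)–O–C9 is the last ring formed, by Shiina lactonisation of a seco acid carrying C4–OAc, a C5/C6 acetonide and C8–OTIPS.
3. The C3–C4 bond comes from a chelation-controlled crotylstannane addition to a C4 aldehyde with a free tertiary C5–OH (sets C3 and C4); the vinyl group is later cleaved to the C2 acid.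
4. The C5/C6 diol comes from substrate-directed dihydroxylation of an (E)-2-methyl enal, itself made by Luche reduction and Ferrier-type hydrolytic opening of a 2,3-cis-2,3-dihydro-4H-pyran-4-one.
5. Key step and first ring: hetero-Diels–Alder reaction of (S)-2-silyloxypropanal (from ethyl (S)-lactate) with a 1-methoxy-3-silyloxy diene sets C7 and C8 from C9. Ring order: dihydropyranone (opened again), dioxolane, nine-membered lactone.

Assumption: (E)-1-methoxy-2-methylpent-1-en-3-one and (R)-γ-decalactone of high ee (the fermentation product derived from ricinoleic acid) are taken as bought.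

Locants C2 to C9 are those of the target's lactone ring (C2 = lactone carbonyl, C9 = ring CH carrying the methyl group). TBS = tert-butyldimethylsilyl, TIPS = triisopropylsilyl, TES = triethylsilyl, TMS = trimethylsilyl.

**Route**

Step 1
Reactants: 1 ethyl (2S)-2-hydroxypropanoate (ethyl (S)-lactate)
Product: 2 ethyl (2S)-2-(TBSO)propanoate
Conditions: TBSCl, imidazole, DMF, 0 °C to rt
Reagents that add atoms: tert-butyl(chloro)dimethylsilane, CC(C)(C)[Si](C)(C)Cl
Why: Imidazole-promoted silyl ether formation leaves the C9 stereocentre untouched and installs a bulky, poorly coordinating group.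

Step 2
Reactants: 2 ethyl (2S)-2-(TBSO)propanoate
Product: 3 (2S)-2-(TBSO)propanal
Conditions: (Me2CHCH2)2AlH (1.05 equiv), CH2Cl2, −78 °C; aq. potassium sodium tartrate
Reagents that add atoms: none
Why: Partial ester reduction: at −78 °C the tetrahedral aluminium hemiacetal survives until work-up, giving the α-silyloxy aldehyde without epimerisation.

Step 3
Reactants: 4 (1E)-1-methoxy-2-methylpent-1-en-3-one
Product: 5 (1E,3Z)-1-methoxy-2-methyl-3-(trimethylsilyloxy)penta-1,3-diene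
Conditions: Me3SiOTf, Et3N, Et2O, 0 °C
Reagents that add atoms: trimethylsilyl trifluoromethanesulfonate, C[Si](C)(C)OS(=O)(=O)C(F)(F)F
Why: Soft enolisation (silyl enol ether formation) gives the more stable (Z)-enol ether, a Danishefsky-type diene with both terminal substituents pointing outward.

Step 4
Reactants: 3 (2S)-2-(TBSO)propanal; 5 (1E,3Z)-1-methoxy-2-methyl-3-(trimethylsilyloxy)penta-1,3-diene
Product: 7 (2R,3R)-2-[(1S)-1-(TBSO)ethyl]-3,5-dimethyl-2,3-dihydro-4H-pyran-4-one, via silyl enol ether cycloadduct 6 (not isolated)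
Conditions: ZnCl2 (1 equiv), THF, rt, 36 h; then CF3CO2H (cat.), CH2Cl2, 0 °C
Reagents that add atoms: none
Why: Lewis-acid-promoted hetero-Diels–Alder reaction (Danishefsky cyclocondensation): endo approach of the ZnCl2-bound aldehyde gives the 2,3-cis ring (C7 methyl syn to C8 oxygen), attack anti to the non-chelating OTBS group (polar Felkin–Anh) sets C8 anti to C9, and acid then unmasks the enone.

Step 5
Reactants: 7 (2R,3R)-2-[(1S)-1-(TBSO)ethyl]-3,5-dimethyl-2,3-dihydro-4H-pyran-4-one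
Product: 9 (2E,4S,5R,6S)-6-(TBSO)-5-hydroxy-2,4-dimethylhept-2-enal, via glycal alcohol 8 (not isolated)
Conditions: NaBH4, CeCl3·7H2O, MeOH, −78 °C; then 0.1 M aq. HCl, THF, 0 °C
Reagents that add atoms: water, O
Why: Luche 1,2-reduction gives a vinylogous hemiacetal alcohol that ionises under mild acid (Ferrier-type allylic transposition, Perlin hydrolysis); water adds at the acetal carbon and the lactol opens and equilibrates to the (E)-enal, which cannot reclose, leaving C7 to C9 untouched.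

Step 6
Reactants: 9 (2E,4S,5R,6S)-6-(TBSO)-5-hydroxy-2,4-dimethylhept-2-enal
Product: 10 (2E,4S,5R,6S)-6-(TBSO)-2,4-dimethyl-5-(TIPSO)hept-2-enal
Conditions: (Me2CH)3SiOTf, 2,6-lutidine, CH2Cl2, −78 to 0 °C
Reagents that add atoms: triisopropylsilyl trifluoromethanesulfonate, CC(C)[Si](OS(=O)(=O)C(F)(F)F)(C(C)C)C(C)C
Why: Silyl ether formation on the only free hydroxyl blocks C8–O with a group that outlasts the later removal of the C9 TBS ether and prevents lactol formation after the next step.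

Step 7
Reactants: 10 (2E,4S,5R,6S)-6-(TBSO)-2,4-dimethyl-5-(TIPSO)hept-2-enal
Product: 11 (2R,3S,4S,5R,6S)-6-(TBSO)-2,3-dihydroxy-2,4-dimethyl-5-(TIPSO)heptanal
Conditions: OsO4 (5 mol%), N-methylmorpholine N-oxide, citric acid, t-BuOH/H2O, rt
Reagents that add atoms: osmium tetroxide, O=[Os](=O)(=O)=O; N-methylmorpholine N-oxide, C[N+]1([O-])CCOCC1; water, O
Why: Upjohn syn-dihydroxylation of the (E)-trisubstituted alkene gives the syn C5/C6 diol; A(1,3) strain with the C5 methyl holds C7–H in the alkene plane, so OsO4 adds anti to the large C8 chain (Kishi/Houk model), placing C6–OH syn to the C7 methyl.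

Step 8
Reactants: 11 (2R,3S,4S,5R,6S)-6-(TBSO)-2,3-dihydroxy-2,4-dimethyl-5-(TIPSO)heptanal
Product: 12 (2R,3S,4R,5R,6S)-6-(TBSO)-2-hydroxy-2,4-dimethyl-3-(TESO)-5-(TIPSO)heptanal
Conditions: Et3SiOTf (1.05 equiv), 2,6-lutidine, CH2Cl2, −78 °C
Reagents that add atoms: triethylsilyl trifluoromethanesulfonate, CC[Si](CC)(CC)OS(=O)(=O)C(F)(F)F
Why: Selective silylation: the secondary C6 hydroxyl reacts far faster than the tertiary C5 hydroxyl, which stays free as the chelating group for the next step.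

Step 9
Reactants: 12 (2R,3S,4R,5R,6S)-6-(TBSO)-2-hydroxy-2,4-dimethyl-3-(TESO)-5-(TIPSO)heptanal
Product: 13 (3S,4R,5S,6S,7R,8R,9S)-9-(TBSO)-3,5,7-trimethyl-6-(TESO)-8-(TIPSO)dec-1-ene-4,5-diol
Conditions: MgBr2·OEt2 (3 equiv), CH2Cl2, −25 °C; then Bu3SnCH2CH=CHCH3 (2 equiv), −25 to 0 °C
Reagents that add atoms: tributyl(but-2-en-1-yl)stannane, CCCC[Sn](CCCC)(CCCC)C/C=C/C
Why: Keck chelation-controlled crotylstannane addition: MgBr2 bridges the aldehyde oxygen and the free C5 hydroxyl (Cram cyclic model), the nucleophile enters from the methyl face to give C4–OH syn to C5–OH, and the open antiperiplanar transition state gives the C3 methyl syn to C4–OH.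

Step 10
Reactants: 13 (3S,4R,5S,6S,7R,8R,9S)-9-(TBSO)-3,5,7-trimethyl-6-(TESO)-8-(TIPSO)dec-1-ene-4,5-diol
Product: 14 (3S,4R,5S,6S,7R,8R,9S)-9-(TBSO)-5-hydroxy-3,5,7-trimethyl-6-(TESO)-8-(TIPSO)dec-1-en-4-yl acetate
Conditions: Ac2O, DMAP (cat.), Et3N, CH2Cl2, 0 °C to rt
Reagents that add atoms: acetic anhydride, CC(=O)OC(C)=O
Why: DMAP-catalysed acetylation esterifies the secondary C4 hydroxyl while the tertiary C5 hydroxyl does not react.

Step 11
Reactants: 14 (3S,4R,5S,6S,7R,8R,9S)-9-(TBSO)-5-hydroxy-3,5,7-trimethyl-6-(TESO)-8-(TIPSO)dec-1-en-4-yl acetate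
Product: 16 C5,C6-acetonide of 15 (2,2-dimethyl-1,3-dioxolane across the C5 and C6 oxygens; C4 acetate; C8 OTIPS; C9 OTBS; terminal vinyl group), via diol acetate 15 (not isolated)
Conditions: PPTS (cat.), MeOH, 0 °C to rt; then 2,2-dimethoxypropane, acetone, PPTS, rt
Reagents that add atoms: 2,2-dimethoxypropane, COC(C)(C)OC
Why: Acid methanolysis removes the labile TES ether in the presence of TBS and TIPS, and transketalisation of the resulting syn-1,2-diol (acetonide formation) masks the γ- and δ-hydroxyls of the future acid.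

Step 12
Reactants: 16 C5,C6-acetonide with terminal vinyl group
Product: 17 seco acid (vinyl group of 16 oxidised to the C2 carboxylic acid; C4 acetate; C5,C6-acetonide; C8 OTIPS; C9 OTBS)
Conditions: RuCl3·3H2O (3 mol%), NaIO4 (4.2 equiv), CCl4/MeCN/H2O, rt
Reagents that add atoms: sodium periodate, [Na+].[O-]I(=O)(=O)=O; water, O
Why: Sharpless oxidative cleavage: RuO4 formed in situ cuts the terminal alkene to the carboxylic acid without touching silyl ethers, acetate or acetonide and without disturbing C3.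

Step 13
Reactants: 17 seco acid with C8 OTIPS and C9 OTBS
Product: 18 C9-hydroxy seco acid (as 17 but C9 OH free)
Conditions: HF·pyridine, pyridine, THF, 0 °C to rt
Reagents that add atoms: none
Why: Selective desilylation: buffered fluoride removes the less hindered secondary TBS ether at C9 much faster than the hindered TIPS ether at C8.

Step 14
Reactants: 18 C9-hydroxy seco acid
Product: 19 nine-membered lactone (oxonan-2-one closed from C2 acid to C9 oxygen; C4 acetate; C5,C6-acetonide; C8 OTIPS)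
Conditions: 2-methyl-6-nitrobenzoic anhydride (MNBA), DMAP, Et3N, CH2Cl2 (1 mM, slow addition), rt
Reagents that add atoms: none
Why: Shiina macrolactonisation: the mixed anhydride is passed by DMAP to the only free hydroxyl (C9) at high dilution, the trans-fused dioxolane pre-organising the chain, and C9 is retained because the acid is the activated partner.

Step 15
Reactants: 19 nine-membered lactone with C8 OTIPS
Product: 20 lactone alcohol (as 19 but C8 OH free)
Conditions: HF·pyridine (excess), THF, rt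
Reagents that add atoms: none
Why: Desilylation under near-neutral fluoride conditions leaves the lactone, acetate and acetonide intact.

Step 16
Reactants: 21 (5R)-5-hexyloxolan-2-one ((R)-γ-decalactone)
Product: 23 (5R)-5-hexylfuran-2(5H)-one, via selenide lactone 22 (not isolated)
Conditions: LiN(CHMe2)2, THF, −78 °C; PhSeCl; then H2O2 (30% aq.), pyridine, CH2Cl2, 0 °C to rt
Reagents that add atoms: none
Why: α-Selenenylation of the lactone enolate followed by oxidation and selenoxide syn-elimination introduces the ring double bond without touching the carbinol stereocentre.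

Step 17
Reactants: 23 (5R)-5-hexylfuran-2(5H)-one
Product: 26 (2Z,4R)-4-(triethylsilyloxy)dec-2-enoic acid, via sodium hydroxy enoate 24 (not isolated), via bis-silylated enoate 25 (not isolated)
Conditions: NaOH (1.0 equiv), MeOH/H2O, 0 °C, then evaporation; Et3SiCl, imidazole, DMF, 0 °C to rt; then THF/pH 6 phosphate buffer, 0 °C
Reagents that add atoms: sodium hydroxide, [Na+].[OH-]; chlorotriethylsilane, CC[Si](Cl)(CC)CC
Why: Lactone saponification opens the butenolide to the hydroxy enoate whose Z geometry is set by the ring, silylation of both oxygens prevents relactonisation, and only the labile silyl ester is hydrolysed.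

Step 18
Reactants: 20 lactone alcohol; 26 (2Z,4R)-4-(triethylsilyloxy)dec-2-enoic acid
Product: 27 C8 ester of 20 with acid 26 (protected target)
Conditions: DCC, DMAP (0.2 equiv), CH2Cl2, 0 °C to rt
Reagents that add atoms: none
Why: Steglich esterification acylates the single free hydroxyl at C8, and sub-stoichiometric DMAP at low temperature preserves the Z alkene.

Step 19
Reactants: 27 protected target
Product: 28 (3R,4R,5R,6S,7S,8R,9S)-4-acetoxy-5,6-dihydroxy-3,5,7,9-tetramethyl-2-oxooxonan-8-yl (2Z,4R)-4-hydroxydec-2-enoate (CNP0240788.3)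
Conditions: CF3CO2H/H2O/THF (2:1:2), 0 °C; pH 7 phosphate buffer work-up
Reagents that add atoms: none
Why: Acetal hydrolysis and desilylation in one cold acidic operation free the C5, C6 and side-chain hydroxyls, with short contact and neutral work-up to limit translactonisation and butenolide formation.

**Compound list**
1 | ethyl (2S)-2-hydroxypropanoate | C[C@H](O)C(=O)OCC | starting material
2 | ethyl (2S)-2-(TBSO)propanoate | C[C@H](O[Si](C)(C)C(C)(C)C)C(=O)OCC | intermediate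
3 | (2S)-2-(TBSO)propanal | C[C@H](O[Si](C)(C)C(C)(C)C)C=O | intermediate
4 | (1E)-1-methoxy-2-methylpent-1-en-3-one | CCC(=O)/C(C)=C/OC | starting material
5 | (1E,3Z)-1-methoxy-2-methyl-3-(trimethylsilyloxy)penta-1,3-diene | C/C=C(\O[Si](C)(C)C)/C(C)=C/OC | intermediate
6 | 2,3,6-all-cis (2R,3R)-2-[(1S)-1-(TBSO)ethyl]-6-methoxy-3,5-dimethyl-4-(trimethylsilyloxy)-3,6-dihydro-2H-pyran | C[C@H](O[Si](C)(C)C(C)(C)C)[C@@H]1O[C@H](OC)C(C)=C(O[Si](C)(C)C)[C@@H]1C | intermediate (not isolated)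
7 | (2R,3R)-2-[(1S)-1-(TBSO)ethyl]-3,5-dimethyl-2,3-dihydro-4H-pyran-4-one | C[C@H](O[Si](C)(C)C(C)(C)C)[C@@H]1OC=C(C)C(=O)[C@@H]1C | intermediate
8 | 2,3,4-all-cis 2-[(1S)-1-(TBSO)ethyl]-3,5-dimethyl-3,4-dihydro-2H-pyran-4-ol | C[C@H](O[Si](C)(C)C(C)(C)C)[C@@H]1OC=C(C)[C@H](O)[C@@H]1C | intermediate (not isolated)
9 | (2E,4S,5R,6S)-6-(TBSO)-5-hydroxy-2,4-dimethylhept-2-enal | C[C@H](O[Si](C)(C)C(C)(C)C)[C@H](O)[C@@H](C)/C=C(\C)C=O | intermediate
10 | (2E,4S,5R,6S)-6-(TBSO)-2,4-dimethyl-5-(TIPSO)hept-2-enal | C[C@H](O[Si](C)(C)C(C)(C)C)[C@H](O[Si](C(C)C)(C(C)C)C(C)C)[C@@H](C)/C=C(\C)C=O | intermediate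
11 | (2R,3S,4S,5R,6S)-6-(TBSO)-2,3-dihydroxy-2,4-dimethyl-5-(TIPSO)heptanal | C[C@H](O[Si](C)(C)C(C)(C)C)[C@H](O[Si](C(C)C)(C(C)C)C(C)C)[C@@H](C)[C@H](O)[C@@](C)(O)C=O | intermediate
12 | (2R,3S,4R,5R,6S)-6-(TBSO)-2-hydroxy-2,4-dimethyl-3-(TESO)-5-(TIPSO)heptanal | C[C@H](O[Si](C)(C)C(C)(C)C)[C@H](O[Si](C(C)C)(C(C)C)C(C)C)[C@@H](C)[C@H](O[Si](CC)(CC)CC)[C@@](C)(O)C=O | intermediate
13 | (3S,4R,5S,6S,7R,8R,9S)-9-(TBSO)-3,5,7-trimethyl-6-(TESO)-8-(TIPSO)dec-1-ene-4,5-diol | C[C@H](O[Si](C)(C)C(C)(C)C)[C@H](O[Si](C(C)C)(C(C)C)C(C)C)[C@@H](C)[C@H](O[Si](CC)(CC)CC)[C@@](C)(O)[C@H](O)[C@@H](C)C=C | intermediate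
14 | (3S,4R,5S,6S,7R,8R,9S)-9-(TBSO)-5-hydroxy-3,5,7-trimethyl-6-(TESO)-8-(TIPSO)dec-1-en-4-yl acetate | C[C@H](O[Si](C)(C)C(C)(C)C)[C@H](O[Si](C(C)C)(C(C)C)C(C)C)[C@@H](C)[C@H](O[Si](CC)(CC)CC)[C@@](C)(O)[C@H](OC(C)=O)[C@@H](C)C=C | intermediate
15 | (3S,4R,5R,6S,7S,8R,9S)-9-(TBSO)-5,6-dihydroxy-3,5,7-trimethyl-8-(TIPSO)dec-1-en-4-yl acetate | C[C@H](O[Si](C)(C)C(C)(C)C)[C@H](O[Si](C(C)C)(C(C)C)C(C)C)[C@@H](C)[C@H](O)[C@@](C)(O)[C@H](OC(C)=O)[C@@H](C)C=C | intermediate (not isolated)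
16 | C5,C6-acetonide of 15 (C4 acetate, C8 OTIPS, C9 OTBS, terminal vinyl group; stereocentres unchanged) | C[C@H](O[Si](C)(C)C(C)(C)C)[C@H](O[Si](C(C)C)(C(C)C)C(C)C)[C@@H](C)[C@@H]1OC(C)(C)O[C@@]1(C)[C@H](OC(C)=O)[C@@H](C)C=C | intermediate
17 | seco acid: C2 carboxylic acid from the vinyl group of 16 (C4 acetate, C5,C6-acetonide, C8 OTIPS, C9 OTBS) | C[C@H](O[Si](C)(C)C(C)(C)C)[C@H](O[Si](C(C)C)(C(C)C)C(C)C)[C@@H](C)[C@@H]1OC(C)(C)O[C@@]1(C)[C@H](OC(C)=O)[C@@H](C)C(=O)O | intermediate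
18 | C9-hydroxy seco acid (as 17, C9 OH free) | C[C@H](O)[C@H](O[Si](C(C)C)(C(C)C)C(C)C)[C@@H](C)[C@@H]1OC(C)(C)O[C@@]1(C)[C@H](OC(C)=O)[C@@H](C)C(=O)O | intermediate
19 | nine-membered lactone (oxonan-2-one; C4 acetate, C5,C6-acetonide, C8 OTIPS) | C[C@H]2[C@H](O[Si](C(C)C)(C(C)C)C(C)C)[C@@H](C)[C@@H]1OC(C)(C)O[C@@]1(C)[C@H](OC(C)=O)[C@@H](C)C(=O)O2 | intermediate
20 | lactone alcohol (as 19, C8 OH free) | C[C@H]2[C@H](O)[C@@H](C)[C@@H]1OC(C)(C)O[C@@]1(C)[C@H](OC(C)=O)[C@@H](C)C(=O)O2 | intermediate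
21 | (5R)-5-hexyloxolan-2-one ((R)-γ-decalactone) | CCCCCC[C@@H]1CCC(=O)O1 | starting material
22 | (5R)-5-hexyl-3-(phenylselanyl)oxolan-2-one (C3 epimers) | CCCCCC[C@@H]1CC([Se]c2ccccc2)C(=O)O1 | intermediate (not isolated)
23 | (5R)-5-hexylfuran-2(5H)-one | CCCCCC[C@@H]1C=CC(=O)O1 | intermediate
24 | sodium (2Z,4R)-4-hydroxydec-2-enoate | CCCCCC[C@@H](O)/C=C\C(=O)[O-].[Na+] | intermediate (not isolated)
25 | triethylsilyl (2Z,4R)-4-(triethylsilyloxy)dec-2-enoate | CCCCCC[C@@H](O[Si](CC)(CC)CC)/C=C\C(=O)O[Si](CC)(CC)CC | intermediate (not isolated)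
26 | (2Z,4R)-4-(triethylsilyloxy)dec-2-enoic acid | CCCCCC[C@@H](O[Si](CC)(CC)CC)/C=C\C(=O)O | intermediate
27 | C8 ester of 20 with 26 (C5,C6-acetonide and side-chain OTES still in place) | CCCCCC[C@@H](O[Si](CC)(CC)CC)/C=C\C(=O)O[C@@H]1[C@@H](C)[C@@H]2OC(C)(C)O[C@@]2(C)[C@H](OC(C)=O)[C@@H](C)C(=O)O[C@H]1C | intermediate
28 | (3R,4R,5R,6S,7S,8R,9S)-4-acetoxy-5,6-dihydroxy-3,5,7,9-tetramethyl-2-oxooxonan-8-yl (2Z,4R)-4-hydroxydec-2-enoate | CCCCCC[C@@H](O)/C=C\C(=O)O[C@@H]1[C@@H](C)[C@H](O)[C@@](C)(O)[C@H](OC(C)=O)[C@@H](C)C(=O)O[C@H]1C | target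

**Step count and risks**

Total: 19 steps. Longest linear sequence: 16 steps (1, 2, 4 to 15, 18, 19) from ethyl (S)-lactate.

Most likely to fail:

- **Step 4 (hetero-Diels–Alder).** Two selectivities must hold at once: endo (2,3-cis) rather than the Mukaiyama-aldol trans pathway, and Felkin rather than chelation control at C8. Fallback, setting out from 3 and replacing the cycloaddition by an allylboration: (Z)-crotylboronic acid pinacol ester (toluene, rt) adds through a closed chair transition state with Felkin selectivity to give (3S,4R,5S)-5-(TBSO)-3-methylhex-1-en-4-ol F1. Silylation with (Me2CH)3SiOTf/2,6-lutidine gives (3S,4R,5S)-5-(TBSO)-3-methyl-4-(TIPSO)hex-1-ene F2. Ozonolysis (O3, CH2Cl2, −78 °C; PPh3) gives (2R,3R,4S)-4-(TBSO)-2-methyl-3-(TIPSO)pentanal F3. Wittig reaction with Ph3P=C(CH3)CHO (toluene, 80 °C) gives the (E)-enal and rejoins the route at 10.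

- **Step 9 (chelation-controlled crotylation).** The free tertiary hydroxyl may chelate poorly or protonate the stannane, which would erode the C4 and C3 selectivity. Fallback, setting out from 12 and using an ester enolate equivalent instead of an allylmetal: Mukaiyama aldol reaction with (E)-1-(benzyloxy)-1-(trimethylsilyloxy)prop-1-ene and TiCl4 (CH2Cl2, −78 °C), where the titanium alkoxide of the C5 hydroxyl forms a rigid chelate and the open transition state gives the syn,syn adduct, the benzyl ester aldol adduct F4. Acetylation (Ac2O, DMAP, Et3N) gives the C4 acetate benzyl ester F5. PPTS/MeOH then 2,2-dimethoxypropane gives the acetonide benzyl ester F6. Hydrogenolysis (H2, Pd/C, EtOAc) frees the acid and rejoins the route at 17.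

- **Step 14 (nine-membered lactonisation).** Medium-ring closure competes with oligomerisation and with β-elimination of the C4 acetate from the activated acid. Fallback, setting out from 18 and closing the ring by C9–O bond formation instead of acyl activation: Dess–Martin oxidation of the C9 hydroxyl gives the C9 methyl ketone acid F7. Reduction with LiBH(CHMeEt)3 (THF, −78 °C; Felkin–Anh, hydride anti to C8–OTIPS) gives the (9R)-hydroxy acid F8. Mitsunobu lactonisation (PPh3, diisopropyl azodicarboxylate, toluene, high dilution) then closes the ring with inversion at C9 and rejoins the route at 19.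

**Further compounds**
F1 | step 4 | (3S,4R,5S)-5-(TBSO)-3-methylhex-1-en-4-ol | C[C@H](O[Si](C)(C)C(C)(C)C)[C@H](O)[C@@H](C)C=C
F2 | step 4 | (3S,4R,5S)-5-(TBSO)-3-methyl-4-(TIPSO)hex-1-ene | C[C@H](O[Si](C)(C)C(C)(C)C)[C@H](O[Si](C(C)C)(C(C)C)C(C)C)[C@@H](C)C=C
F3 | step 4 | (2R,3R,4S)-4-(TBSO)-2-methyl-3-(TIPSO)pentanal | C[C@H](O[Si](C)(C)C(C)(C)C)[C@H](O[Si](C(C)C)(C(C)C)C(C)C)[C@@H](C)C=O
F4 | step 9 | benzyl ester aldol adduct (C2 benzyl ester, C3 methyl, C4 and C5 hydroxyls free, C6 OTES, C8 OTIPS, C9 OTBS) | C[C@H](O[Si](C)(C)C(C)(C)C)[C@H](O[Si](C(C)C)(C(C)C)C(C)C)[C@@H](C)[C@H](O[Si](CC)(CC)CC)[C@@](C)(O)[C@H](O)[C@@H](C)C(=O)OCc1ccccc1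
F5 | step 9 | C4 acetate of F4 | C[C@H](O[Si](C)(C)C(C)(C)C)[C@H](O[Si](C(C)C)(C(C)C)C(C)C)[C@@H](C)[C@H](O[Si](CC)(CC)CC)[C@@](C)(O)[C@H](OC(C)=O)[C@@H](C)C(=O)OCc1ccccc1
F6 | step 9 | benzyl ester of seco acid 17 (C4 acetate, C5,C6-acetonide, C8 OTIPS, C9 OTBS) | C[C@H](O[Si](C)(C)C(C)(C)C)[C@H](O[Si](C(C)C)(C(C)C)C(C)C)[C@@H](C)[C@@H]1OC(C)(C)O[C@@]1(C)[C@H](OC(C)=O)[C@@H](C)C(=O)OCc1ccccc1
F7 | step 14 | C9 methyl ketone acid (18 with C9 OH oxidised to C=O) | CC(=O)[C@H](O[Si](C(C)C)(C(C)C)C(C)C)[C@@H](C)[C@@H]1OC(C)(C)O[C@@]1(C)[C@H](OC(C)=O)[C@@H](C)C(=O)O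
F8 | step 14 | (9R)-hydroxy seco acid (C9 epimer of 18) | C[C@@H](O)[C@H](O[Si](C(C)C)(C(C)C)C(C)C)[C@@H](C)[C@@H]1OC(C)(C)O[C@@]1(C)[C@H](OC(C)=O)[C@@H](C)C(=O)O
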